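A slow feed of incoming ligand looks like the gentle way to stop at one exchange, but at the opening of blue the ligand is still arriving while the starting complex stands at its full charge against itself.

in all of them: leaving ligand 5.00 equiv; time 50 s

|  | starting complex | incoming ligand | temperature | remark |
|---|---|---|---|---|
| grey | 5.0 × 10⁻⁴ M | 0.900 equiv | 90 °C | everything together at the start |
| blue | 5.0 × 10⁻⁴ M | 0.900 equiv (fed, over 10 s) | 90 °C | all else is in the flask from the start; the feed brings no volume worth counting |
| red | 5.0 × 10⁻⁴ M (fed, over 10 s) | 0.900 equiv | 90 °C | all else is in the flask from the start; the feed brings no volume worth counting |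
| ochre | 5.0 × 10⁻⁴ M | 0.900 equiv (fed, over 10 s) |  | the addition at 50 °C, then warmed to 90 °C; the feed brings no volume worth counting |

    complex with two exchanged + incoming ligand → leaving ligand + complex with three exchanged (k1 = 180 M⁻¹ s⁻¹, Ea1 = 53.0 kJ mol⁻¹)
    crystals ⇌ complex with one exchanged, rate k2*(cs2 - [complex with one exchanged]) while solid is left; crystals form when [complex with one exchanged] > cs2 (cs2 = 0.24 mM, k2 = 6.2 s⁻¹)
    2 starting complex → self-condensation product (k3 = 110 M⁻¹ s⁻¹, Ea3 = 40.0 kJ mol⁻¹)
    complex with one exchanged + incoming ligand → leaving ligand + complex with two exchanged (k4 = 410 M⁻¹ s⁻¹, Ea4 = 57.0 kJ mol⁻¹)
    starting complex + complex with one exchanged ⇌ idle adduct, settled at all times (K5 = 23000 M⁻¹, ΔH5 = −66.0 kJ mol⁻¹)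
    starting complex + incoming ligand → leaving ligand + complex with one exchanged (k6 = 820 M⁻¹ s⁻¹, Ea6 = 37.0 kJ mol⁻¹)
    (constants at 90 °C)

- percentages count the starting complex that a species holds: one idle adduct or self-condensation product counts as two
- complex with one exchanged is meant together with its idle adduct and crystals
- a step written with two of one species runs at k times the square of its concentration and takes two of it each time
- solid, in amounts per volume of the solution: crystals
- the list of constants is for 90 °C, to be carried to other temperatures by the activation energies and enthalpies
- in an amount of complex with one exchanged, one idle adduct counts as one complex with one exchanged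

- which flask leads in amount of complex with one exchanged, in percent of the starting complex charged ("all alike" within 1.5 percentage points) (grey / blue / red / ochre / all alike)
- how much complex with one exchanged is there at the end, in percent of the starting complex charged: grey
- how much complex with one exchanged is there at the end, in percent of the starting complex charged: blue
- how much complex with one exchanged is there at the end, in percent of the starting complex charged: red
- how much complex with one exchanged is there at the end, in percent of the starting complex charged: ochre

I write M for the starting complex and X for the incoming ligand. M has two one-way exits: exchange with X at k_e[M][X], with k_e = 820 M⁻¹ s⁻¹, and self-condensation at 2k_c[M]·[M], with k_c = 110 M⁻¹ s⁻¹, two M going at each turn. Dividing one loss by the other removes a factor [M]: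

ρ = k_e[X] / (2 k_c [M])

What I need is [X] and [M], so I freeze what hardly moves at the opening. At the opening of blue, [M] stands near its charge, and an X lives about 2.44 s against it, shorter than the feed time of 10 s. So for that opening I take X as eaten about as fast as it arrives, a freeze that holds for as long as [M] stays near its charge:

[X] ≈ feed rate / (k_e[M]) = 0.110 mM

ρ(blue) = 0.818

This is the split ratio, the M leaving by exchange for each M lost to self-condensation, a selectivity factor. In blue, then, condensation opens ahead of exchange.

Grey has all of X from the start, so [X]/[M] is the equivalents charged:

ρ(grey) = 3.35

Red turns the freeze round: at the opening X stands near its charge, and I set M where its feed equals its exchange, leaving the idle adduct aside.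

[M] ≈ 0.136 mM

ρ(red) = 12.4

Ochre repeats blue's form with k_c carried to 50 °C:

ρ(ochre) ≈ 4.22

That value is loose, since at 50 °C an X lives about 11.1 s, longer than the feed. These are opening values, and they speak of condensation, not of a second exchange, so I commit to an order and no percentages: red leads and blue trails.

The forecast also picks red, with 41% for grey (36% to 46%), 28% for blue (22% to 34%), 44% for red (37% to 50%) and 41% for ochre (34% to 47%), on the ground that “feeding the starting complex (red) minimises that loss”.

The run gives 41.7% for grey, 27.8% for blue, 43.6% for red and 38.1% for ochre, so red leads; with red's feed shortened to 1.00 s, red gives 42.5%, a lead over grey of 0.80 percentage points, less than the margin of 1.5 points. At the end of red's feed, at 10.0 s, the exchanged complexes, bound forms counted, hold 43.0% against 3.55% in self-condensation product, a ratio summed over the feed of 12.1. The neighbour of blue charged with 3.0 × 10⁻⁴ M reckons to an opening ratio of 1.36 and ends with 33.2% of complex with one exchanged and 27.6% of self-condensation product, against blue's 32.5%.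

Its constants are those of an exercise.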